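**Retrosynthetic overview**

1. Atom labels: the carbocycle is C1'–C6' (C1' bears Ca, C4' bears CH3 and OH, C5' bears Br). The diene is Ca(CH3)=Cb–Cc=Cd. The oxane is O1–C6 (C2 bears two CH3, C3 bears Br, C6 bears CH3 and Cd).
2. Feature on which the strategy rests: in the six-membered carbocycle the stereocentre C1' lies para to the methyl-bearing C4'. The heteroatoms on C4' and C5' mark a former C4'=C5' alkene. This is the para adduct of isoprene with an acrylate whose ester carbon is Ca.
3. Disconnections: Cb–Cc (Negishi coupling); Ca–CH3 and Cb–I (methylalumination–iodination of a C1' alkyne); C5'–Br (bromide inversion of the trans-diaxial diol through its cyclic sulfate); C4'–O and C5'–O (epoxidation, hydrolysis); C1'–C6' and C2'–C3' ([4+2]).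
4. Oxane partner: O1–C2 and C3–Br come from a 6-endo bromoetherification of (R)-linalool, whose carbinol carbon becomes C6. The vinyl group is then converted to ethynyl as the source of the alkenylmetal.
5. Ring order: the carbocycle is closed first (step 1), the oxane is closed separately (step 12), and the two are joined in step 15.

Key step: step 1

Assumption: the oxazaborolidinium ion made from (R)-α,α-diphenylprolinol is taken to expose the acrylate face that leads to (S)-3, as its binding model for acrylates predicts. If the optical rotation of 3 shows the opposite sense, the catalyst from (S)-α,α-diphenylprolinol is used and nothing else changes.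

**Step 1**
Reactants: 1 isoprene (2-methylbuta-1,3-diene); 2 2,2,2-trifluoroethyl acrylate
Product: 3 2,2,2-trifluoroethyl (1S)-4-methylcyclohex-3-ene-1-carboxylate
Conditions: (R)-3,3-diphenyl-1-(2-methylphenyl)tetrahydro-1H,3H-pyrrolo[1,2-c][1,3,2]oxazaborole (10 mol %), HN(SO2CF3)2 (8 mol %), 1 (5 equiv), CH2Cl2, −20 → 0 °C
Reagents that add atoms: none
Why: N-protonation of the oxazaborolidine by HN(SO2CF3)2 gives a cationic boron Lewis acid that binds the acrylate carbonyl and holds the s-trans enoate over one of its phenyl groups through an α-C–H···O contact, so that only one enantioface of the C=C bond is open. Isoprene adds to that face in a concerted but asynchronous, suprafacial [4+2] cycloaddition; the closest known reaction type is the oxazaborolidinium-catalysed Diels–Alder reaction of 2-substituted butadienes with acrylates. The single ring, carbocycle C1'–C6', is closed by the cycloaddition itself, the bond C2'–C3' (acrylate β-carbon to isoprene C1) being further advanced in the transition state than C1'–C6' (acrylate α-carbon to isoprene C4). The only new stereocentre, C1', is set as S by the catalyst-controlled face selection at the acrylate α-carbon, and endo/exo orientation has no stereochemical consequence because the diene termini carry only hydrogen. The step needs para over meta regioselectivity, which the C2 methyl group of isoprene secures by raising the HOMO coefficient at C1, an effect that the Lewis acid amplifies by polarising the acrylate LUMO towards its β-carbon. The electron-poor trifluoroethyl ester makes the acrylate reactive enough for an unactivated acyclic diene below room temperature, and a slight deficit of acid relative to the oxazaborolidine avoids cationic polymerisation of isoprene.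

**Step 2**
Reactants: 3 2,2,2-trifluoroethyl (1S)-4-methylcyclohex-3-ene-1-carboxylate
Product: 4 2,2,2-trifluoroethyl (3S)-6-methyl-7-oxabicyclo[4.1.0]heptane-3-carboxylate, used as the mixture of the (1R,3S,6S) epoxide (oxygen trans to the ester) and the (1S,3S,6R) epoxide (oxygen cis to the ester)
Conditions: mCPBA, CH2Cl2, 0 °C
Reagents that add atoms: 3-chloroperoxybenzoic acid (mCPBA), O=C(OO)c1cccc(Cl)c1
Why: In this Prilezhaev epoxidation the electron-rich trisubstituted C4'=C5' alkene is the only site that reacts with the peracid, the remote C1' ester gives little facial bias so both cis-fused epoxides are expected, and this is harmless because step 3 is designed to funnel both into one diol.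

**Step 3**
Reactants: 4 epoxide mixture
Product: 5 2,2,2-trifluoroethyl (1S,3R,4R)-3,4-dihydroxy-4-methylcyclohexane-1-carboxylate (C4'–OH cis and C5'–OH trans to the ester, both hydroxyls axial)
Conditions: HClO4 (5 mol %), THF–H2O (3:1), 0 °C → rt
Reagents that add atoms: water, O
Why: In this acid-catalysed epoxide hydrolysis under Fürst–Plattner (trans-diaxial) control, with the ester equatorial, the epoxide trans to the ester is opened by water at tertiary C4' and the epoxide cis to the ester at secondary C5', each by anti attack, so both should converge on the same trans-diaxial diol (4'R,5'R), as the two 1,2-oxides of limonene do.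

**Step 4**
Reactants: 5 diol
Product: 6 2,2,2-trifluoroethyl (3aR,6S,7aR)-3a-methylhexahydro-1,3,2-benzodioxathiole-6-carboxylate 2-oxide (trans-fused cyclic sulfite, both sulfur epimers)
Conditions: SOCl2 (1.3 equiv), Et3N (3 equiv), CH2Cl2, 0 °C
Reagents that add atoms: thionyl chloride, O=S(Cl)Cl
Why: In this cyclic sulfite formation from a 1,2-diol the secondary chlorosulfite is captured at sulfur by the neighbouring tertiary hydroxyl after ring inversion to the diequatorial diol conformer, no C–O bond is broken so both carbinol configurations are kept, and the amine keeps HCl away from the tertiary carbinol.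

**Step 5**
Reactants: 6 cyclic sulfite
Product: 7 2,2,2-trifluoroethyl (3aR,6S,7aR)-3a-methylhexahydro-1,3,2-benzodioxathiole-6-carboxylate 2,2-dioxide (trans-fused cyclic sulfate)
Conditions: RuCl3·3H2O (1 mol %), NaIO4 (1.5 equiv), MeCN–CH2Cl2–H2O, 0 °C
Reagents that add atoms: sodium periodate, [Na+].[O-]I(=O)(=O)=O
Why: The RuO4-catalysed oxidation of a cyclic sulfite to the cyclic sulfate acts only at sulfur, removes the sulfur stereocentre, is fast at 0 °C, and leaves the ester and the saturated ring untouched.

**Step 6**
Reactants: 7 cyclic sulfate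
Product: 9 2,2,2-trifluoroethyl (1S,3S,4R)-3-bromo-4-hydroxy-4-methylcyclohexane-1-carboxylate, via lithium bromoalkyl sulfate 8 (not isolated)
Conditions: LiBr (3 equiv), THF, rt → 50 °C; then H2SO4 (cat.), H2O (2 equiv), THF, rt
Reagents that add atoms: lithium bromide, [Li+].[Br-]
Why: In this SN2 opening of a cyclic sulfate by halide, bromide attacks secondary C5' rather than fully substituted C4' and comes in anti to the C5'–O bond and anti to the C4' methyl group, which inverts C5' to S (Br cis to the C4' oxygen), while the equatorial leaving group has no antiperiplanar hydrogen for E2 and the C4' oxygen stays a non-nucleophilic sulfate so that no epoxide can form, and the monoester is then hydrolysed at S–O with retention at C4', its ionisation being retarded by the β-bromine.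

**Step 7**
Reactants: 9 cis-bromohydrin ester
Product: 10 2,2,2-trifluoroethyl (1S,3S,4R)-3-bromo-4-methyl-4-(triethylsilyloxy)cyclohexane-1-carboxylate
Conditions: TESOTf (1.5 equiv), 2,6-lutidine (2.5 equiv), CH2Cl2, −78 → 0 °C
Reagents that add atoms: triethylsilyl trifluoromethanesulfonate, CC[Si](CC)(CC)OS(=O)(=O)C(F)(F)F
Why: A silyl triflate with a hindered base silylates even this hindered tertiary alcohol, and the ether is needed because an aluminium alkoxide gauche to the equatorial bromide in step 11 could set off a semipinacol ring contraction.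

**Step 8**
Reactants: 10 silyl ether ester
Product: 11 [(1S,3S,4R)-3-bromo-4-methyl-4-(triethylsilyloxy)cyclohexyl]methanol
Conditions: DIBAL-H (2.5 equiv), CH2Cl2, −78 → −20 °C; aq. potassium sodium tartrate
Reagents that add atoms: none
Why: The hydride reduction is taken through to the primary alcohol because the tetrahedral intermediate of a trifluoroethyl ester collapses too easily to stop at the aldehyde, and the secondary bromide and the silyl ether are inert to DIBAL-H at low temperature.

**Step 9**
Reactants: 11 primary alcohol
Product: 12 (1S,3S,4R)-3-bromo-4-methyl-4-(triethylsilyloxy)cyclohexane-1-carbaldehyde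
Conditions: Dess–Martin periodinane (1.3 equiv), CH2Cl2, 0 °C → rt
Reagents that add atoms: none
Why: The Dess–Martin oxidation is close to neutral and stops at the aldehyde, so the α-stereocentre C1' should not epimerise and no other group is oxidisable.

**Step 10**
Reactants: 12 aldehyde
Product: 13 {[(1R,2S,4S)-2-bromo-4-ethynyl-1-methylcyclohexyl]oxy}triethylsilane
Conditions: dimethyl (1-diazo-2-oxopropyl)phosphonate (1.5 equiv), K2CO3 (2 equiv), MeOH, 0 °C → rt (reagent and base premixed, aldehyde added last)
Reagents that add atoms: dimethyl (1-diazo-2-oxopropyl)phosphonate, COP(=O)(OC)C(=[N+]=[N-])C(C)=O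
Why: In this Ohira–Bestmann variant of the Seyferth–Gilbert homologation the diazophosphonate anion adds to the aldehyde faster than the mild carbonate base enolises it, so C1' should be kept, and the equatorial bromide, which has no antiperiplanar hydrogen, and the tertiary silyl ether tolerate K2CO3/MeOH.

**Step 11**
Reactants: 13 alkyne
Product: 15 {[(1R,2S,4S)-2-bromo-4-[(1E)-1-iodoprop-1-en-2-yl]-1-methylcyclohexyl]oxy}triethylsilane, via dimethyl(alkenyl)alane 14 (not isolated)
Conditions: Me3Al (3 equiv), Cp2ZrCl2 (25 mol %), CH2Cl2, 0 °C → rt; then I2, THF, −30 → 0 °C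
Reagents that add atoms: trimethylaluminium, C[Al](C)C; iodine, [I][I]
Why: In this Negishi zirconium-catalysed methylalumination CH3 and Al add syn, with CH3 on the internal carbon Ca and Al on the terminal carbon Cb, iodinolysis of the C–Al bond goes with retention to give the E-trisubstituted alkenyl iodide, and silyl ethers and unactivated alkyl bromides are tolerated.

**Step 12**
Reactants: 16 (R)-(−)-linalool, (3R)-3,7-dimethylocta-1,6-dien-3-ol
Product: 17 (3S,6R)-3-bromo-6-ethenyl-2,2,6-trimethyloxane (Br trans to vinyl, both equatorial)
Conditions: 2,4,4,6-tetrabromocyclohexa-2,5-dien-1-one (1.05 equiv), MeNO2, 0 °C → rt, dark; chromatography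
Reagents that add atoms: 2,4,4,6-tetrabromocyclohexa-2,5-dien-1-one, O=C1C(Br)=CC(Br)(Br)C=C1Br
Why: In this bromonium-induced 6-endo bromoetherification the bromonium ion forms on the more electron-rich trisubstituted alkene and the tertiary hydroxyl opens it anti at the tertiary carbon (Markovnikov, favoured in the polar solvent), which closes the oxane through O1–C2 with Br on C3, C6 keeps the R configuration of linalool because its C–O bond is untouched, and since remote C6 gives no facial bias the wanted (3S,6R) isomer has to be separated from its C3 epimer and from the 5-exo oxolanes.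

**Step 13**
Reactants: 17 vinyl oxane
Product: 19 (2R,5S)-5-bromo-2,6,6-trimethyloxane-2-carbaldehyde, via secondary ozonide 18 (not isolated)
Conditions: O3, CH2Cl2, −78 °C; then PPh3, −78 °C → rt
Reagents that add atoms: ozone, [O-][O+]=O
Why: Ozonolysis with reductive work-up cleaves the only alkene, and the resulting aldehyde has a fully substituted α-carbon and therefore cannot epimerise.

**Step 14**
Reactants: 19 oxane aldehyde
Product: 20 (3S,6R)-3-bromo-6-ethynyl-2,2,6-trimethyloxane
Conditions: dimethyl (1-diazo-2-oxopropyl)phosphonate (1.5 equiv), K2CO3 (2 equiv), MeOH, 0 °C → rt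
Reagents that add atoms: dimethyl (1-diazo-2-oxopropyl)phosphonate, COP(=O)(OC)C(=[N+]=[N-])C(C)=O
Why: The Ohira–Bestmann homologation works on non-enolisable α-alkoxy aldehydes, and the hindered equatorial bromide next to the quaternary C2 resists substitution and elimination under carbonate in methanol.

**Step 15**
Reactants: 20 oxane alkyne (1.3 equiv); 15 alkenyl iodide
Product: 23 {[(1R,2S,4S)-2-bromo-4-{(2E,4E)-5-[(2R,5S)-5-bromo-2,6,6-trimethyloxan-2-yl]penta-2,4-dien-2-yl}-1-methylcyclohexyl]oxy}triethylsilane, via alkenylzirconocene chloride 21 (not isolated), via alkenylzinc chloride 22 (not isolated)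
Conditions: 20, Cp2ZrHCl (1.4 equiv), THF, rt, dark; ZnCl2 (1.4 equiv), 0 °C; then 15, Pd(PPh3)4 (5 mol %), THF, rt
Reagents that add atoms: none
Why: In this hydrozirconation–transmetalation–Negishi sequence Zr–H adds syn with zirconium on the unhindered terminal carbon (E-alkenylmetal), zinc takes over the alkenyl group with retention, zerovalent palladium inserts only into the alkenyl C–I bond and not into the unactivated secondary C–Br bonds, and the Cb–Cc bond forms with retention of both alkene geometries under base-free conditions.

**Step 16**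
Reactants: 23 silyl-protected diene
Product: 24 (1R,2S,4S)-2-bromo-4-{(2E,4E)-5-[(2R,5S)-5-bromo-2,6,6-trimethyloxan-2-yl]penta-2,4-dien-2-yl}-1-methylcyclohexan-1-ol (target)
Conditions: HF·pyridine, pyridine, THF, 0 °C → rt
Reagents that add atoms: none
Why: Fluoride-driven desilylation in a pyridine-buffered medium frees the tertiary alcohol without ever forming a free alkoxide next to the bromide and without enough acidity to ionise the dienylic C6–O1 bond, and no stereocentre is touched.

**Compound list**

1 | isoprene | C=CC(C)=C | starting material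
2 | 2,2,2-trifluoroethyl acrylate | C=CC(=O)OCC(F)(F)F | starting material
3 | 2,2,2-trifluoroethyl (1S)-4-methylcyclohex-3-ene-1-carboxylate | O=C(OCC(F)(F)F)[C@H]1CCC(C)=CC1 | intermediate
4 | 2,2,2-trifluoroethyl (3S)-6-methyl-7-oxabicyclo[4.1.0]heptane-3-carboxylate, both cis-fused epoxide diastereomers | O=C(OCC(F)(F)F)[C@H]1CCC2(C)OC2C1 | intermediate
5 | 2,2,2-trifluoroethyl (1S,3R,4R)-3,4-dihydroxy-4-methylcyclohexane-1-carboxylate | O=C(OCC(F)(F)F)[C@H]1CC[C@@](C)(O)[C@H](O)C1 | intermediate
6 | trans-fused cyclic sulfite of 5 (3aR,6S,7aR; both sulfur epimers) | O=C(OCC(F)(F)F)[C@H]1CC[C@@]2(C)OS(=O)O[C@@H]2C1 | intermediate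
7 | trans-fused cyclic sulfate of 5 (3aR,6S,7aR) | O=C(OCC(F)(F)F)[C@H]1CC[C@@]2(C)OS(=O)(=O)O[C@@H]2C1 | intermediate
8 | lithium (1R,2S,4S)-2-bromo-1-methyl-4-[(2,2,2-trifluoroethoxy)carbonyl]cyclohexyl sulfate | O=C(OCC(F)(F)F)[C@H]1CC[C@@](C)(OS(=O)(=O)[O-])[C@@H](Br)C1.[Li+] | intermediate
9 | 2,2,2-trifluoroethyl (1S,3S,4R)-3-bromo-4-hydroxy-4-methylcyclohexane-1-carboxylate | O=C(OCC(F)(F)F)[C@H]1CC[C@@](C)(O)[C@@H](Br)C1 | intermediate
10 | 2,2,2-trifluoroethyl (1S,3S,4R)-3-bromo-4-methyl-4-(triethylsilyloxy)cyclohexane-1-carboxylate | O=C(OCC(F)(F)F)[C@H]1CC[C@@](C)(O[Si](CC)(CC)CC)[C@@H](Br)C1 | intermediate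
11 | [(1S,3S,4R)-3-bromo-4-methyl-4-(triethylsilyloxy)cyclohexyl]methanol | OC[C@H]1CC[C@@](C)(O[Si](CC)(CC)CC)[C@@H](Br)C1 | intermediate
12 | (1S,3S,4R)-3-bromo-4-methyl-4-(triethylsilyloxy)cyclohexane-1-carbaldehyde | O=C[C@H]1CC[C@@](C)(O[Si](CC)(CC)CC)[C@@H](Br)C1 | intermediate
13 | {[(1R,2S,4S)-2-bromo-4-ethynyl-1-methylcyclohexyl]oxy}triethylsilane | C#C[C@H]1CC[C@@](C)(O[Si](CC)(CC)CC)[C@@H](Br)C1 | intermediate
14 | dimethyl{(1E)-2-[(1S,3S,4R)-3-bromo-4-methyl-4-(triethylsilyloxy)cyclohexyl]prop-1-en-1-yl}alane | C/C(=C\[Al](C)C)[C@H]1CC[C@@](C)(O[Si](CC)(CC)CC)[C@@H](Br)C1 | intermediate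
15 | {[(1R,2S,4S)-2-bromo-4-[(1E)-1-iodoprop-1-en-2-yl]-1-methylcyclohexyl]oxy}triethylsilane | C/C(=C\I)[C@H]1CC[C@@](C)(O[Si](CC)(CC)CC)[C@@H](Br)C1 | intermediate
16 | (R)-(−)-linalool | C=C[C@](C)(O)CCC=C(C)C | starting material
17 | (3S,6R)-3-bromo-6-ethenyl-2,2,6-trimethyloxane | C=C[C@@]1(C)CC[C@H](Br)C(C)(C)O1 | intermediate
18 | 3-[(2R,5S)-5-bromo-2,6,6-trimethyloxan-2-yl]-1,2,4-trioxolane (both epimers at the trioxolane carbon) | C2OOC(O2)[C@@]1(C)CC[C@H](Br)C(C)(C)O1 | intermediate
19 | (2R,5S)-5-bromo-2,6,6-trimethyloxane-2-carbaldehyde | O=C[C@@]1(C)CC[C@H](Br)C(C)(C)O1 | intermediate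
20 | (3S,6R)-3-bromo-6-ethynyl-2,2,6-trimethyloxane | C#C[C@@]1(C)CC[C@H](Br)C(C)(C)O1 | intermediate
21 | chlorobis(cyclopentadienyl){(E)-2-[(2R,5S)-5-bromo-2,6,6-trimethyloxan-2-yl]ethenyl}zirconium | Cl[Zr](/C=C/[C@@]1(C)CC[C@H](Br)C(C)(C)O1)(C2C=CC=C2)C3C=CC=C3 | intermediate
22 | chloro{(E)-2-[(2R,5S)-5-bromo-2,6,6-trimethyloxan-2-yl]ethenyl}zinc | Cl[Zn]/C=C/[C@@]1(C)CC[C@H](Br)C(C)(C)O1 | intermediate
23 | triethylsilyl ether of the target at the C4' oxygen | C/C(=C\C=C\[C@@]1(C)CC[C@H](Br)C(C)(C)O1)[C@H]1CC[C@@](C)(O[Si](CC)(CC)CC)[C@@H](Br)C1 | intermediate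
24 | (1R,2S,4S)-2-bromo-4-{(2E,4E)-5-[(2R,5S)-5-bromo-2,6,6-trimethyloxan-2-yl]penta-2,4-dien-2-yl}-1-methylcyclohexan-1-ol | C/C(=C\C=C\[C@@]1(C)CC[C@H](Br)C(C)(C)O1)[C@H]1CC[C@@](C)(O)[C@@H](Br)C1 | target

**Step count**

Total step count: 16.
Longest linear sequence: 13 steps (steps 1–11, 15 and 16). The oxane branch contributes steps 12–14.

**Steps most likely to fail**

**Step 6.**
- Substitution may be slow, because in the trans-fused bicycle the incoming bromide is syn-axial to the C1' ester.
- The tertiary C4'–O bond may ionise during the opening or during the acid hydrolysis. This would lead to elimination or to loss of configuration at C4'.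
- The fallback sets out from 5 and comes back at 10. It replaces the tethered leaving group with an untethered axial one.
- Diol 5 is sulfonylated only at the secondary hydroxyl (ClCH2SO2Cl, pyridine, CH2Cl2, 0 °C) to give the hydroxy chloromethanesulfonate F1.
- The tertiary hydroxyl is capped at once (TESOTf, 2,6-lutidine, −78 → 0 °C) to give the silyl ether sulfonate F2, so that epoxide closure is blocked.
- The axial sulfonate is then displaced with inversion by LiBr in DMF at 40–60 °C, which gives 10 directly.

**Step 12.**
- Closure in the 5-exo mode may compete.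
- There is no facial selectivity with respect to the remote C6 centre.
- Some attack of the bromonium source on the vinyl group is possible, so throughput of the wanted isomer may be low.
- The fallback sets out from 16 and comes back at 17. It uses intramolecular oxymercuration, which is reversible and strictly Markovnikov and therefore avoids the 5-exo mode.
- Hg(OCOCF3)2 (1 equiv) in MeCN at −20 °C should give the oxanylmercury trifluoroacetate F3.
- Exchange with aqueous KBr gives the oxanylmercury bromide F4, at which stage the C3 epimers are separated.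
- One equivalent of Br2 in pyridine at 0 °C in the dark cleaves the C–Hg bond with retention to give 17.
- In either approach the unwanted β-bromo ether isomers can be returned to 16 by reductive ring opening with zinc in ethanol.

**Step 3.**
- Stereoconvergence may be incomplete. The epoxide cis to the ester must open at the secondary carbon against the electronic preference for the tertiary one, and an ester is a weaker conformational anchor than an alkyl group.
- The ester carbonyl may also participate, with lactonisation.
- The fallback sets out from 3 and comes back at 5. It uses two openings that are each matched in regiochemistry and diaxial geometry.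
- NBS in aqueous acetone at 0 °C should give the trans-diaxial bromohydrin F5. Water attacks C4' on the face cis to the ester, and bromine sits on C5' trans to it.
- Excess KOH in DMSO–H2O closes F5 to a single epoxide and saponifies the ester, giving the potassium epoxy carboxylate F6.
- On warming to 80 °C, hydroxide opens F6 by SN2 at the less hindered C5'. Cold acidification then gives the dihydroxy acid F7.
- O-alkylation of the carboxylate of F7 with CF3CH2OSO2CF3 and K2CO3 in DMF at rt gives 5 without activating the acid towards lactonisation.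

**Further compounds**

F1 | step 6 | 2,2,2-trifluoroethyl (1S,3R,4R)-3-[(chloromethanesulfonyl)oxy]-4-hydroxy-4-methylcyclohexane-1-carboxylate | O=C(OCC(F)(F)F)[C@H]1CC[C@@](C)(O)[C@H](OS(=O)(=O)CCl)C1
F2 | step 6 | 2,2,2-trifluoroethyl (1S,3R,4R)-3-[(chloromethanesulfonyl)oxy]-4-methyl-4-(triethylsilyloxy)cyclohexane-1-carboxylate | O=C(OCC(F)(F)F)[C@H]1CC[C@@](C)(O[Si](CC)(CC)CC)[C@H](OS(=O)(=O)CCl)C1
F3 | step 12 | [(3S,6R)-6-ethenyl-2,2,6-trimethyloxan-3-yl]mercury trifluoroacetate | C=C[C@@]1(C)CC[C@H]([Hg]OC(=O)C(F)(F)F)C(C)(C)O1
F4 | step 12 | bromo[(3S,6R)-6-ethenyl-2,2,6-trimethyloxan-3-yl]mercury | C=C[C@@]1(C)CC[C@H]([Hg]Br)C(C)(C)O1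
F5 | step 3 | 2,2,2-trifluoroethyl (1S,3R,4R)-3-bromo-4-hydroxy-4-methylcyclohexane-1-carboxylate | O=C(OCC(F)(F)F)[C@H]1CC[C@@](C)(O)[C@H](Br)C1
F6 | step 3 | potassium (1S,3S,6R)-6-methyl-7-oxabicyclo[4.1.0]heptane-3-carboxylate | [K+].[O-]C(=O)[C@H]1CC[C@@]2(C)O[C@H]2C1
F7 | step 3 | (1S,3R,4R)-3,4-dihydroxy-4-methylcyclohexane-1-carboxylic acid | O=C(O)[C@H]1CC[C@@](C)(O)[C@H](O)C1
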